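**Retrosynthetic overview**
1. The plan rests on C5 of the 1,2-dioxolane (ring O1–O2–C3–C4–C5): a fully substituted peroxide carbon bearing a methyl group, which is the Markovnikov adduct of O1 to a C5=CH2 unit. Cutting O1–C5 gives an acyclic C3 tertiary hydroperoxide with a 2-alkylallyl arm; divalent mercury closes it and hydride turns CH2Hg into the methyl.
2. The acid goes back to a TBDPS-protected hydroxyethyl arm, and the triene to a Julia–Kocienski union (C9=C10 of the side chain) of a chain-end tetrazolyl sulfone with (2E,4E)-hepta-2,4-dienal. Both follow ring closure, because a triene would compete for mercury.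
3. The C3–OOH bond comes from invertive perhydrolysis of a 2,2-disubstituted oxetane. The oxetane comes from sulfoxonium-ylide ring expansion of the epoxide built from (R)-2-methylglycidol and an alkenyl Grignard reagent (8-bromooctan-1-ol + 2,3-dibromopropene).
4. Ring order: oxirane, then oxetane (both temporary, both carrying the future C3), then the 1,2-dioxolane, the only ring of the target, in step 8.

Key step: step 8

Remark: step 8 is expected to give both C5 epimers; it is assumed that the unwanted one can be removed by chromatography at compound 18, and only the wanted series is written.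

**Step 1**
Reactants: 1 8-bromooctan-1-ol
Product: 2 (8-bromooctyloxy)(tert-butyl)dimethylsilane
Conditions: TBSCl, imidazole, CH2Cl2, 0 °C to rt
Reagents that add atoms: tert-butyldimethylsilyl chloride, CC(C)(C)[Si](C)(C)Cl
Why: Imidazole-promoted silylation of a primary alcohol gives a TBS ether that tolerates Grignard formation and can later be removed beside a TBDPS ether.

**Step 2**
Reactants: 2 (8-bromooctyloxy)(tert-butyl)dimethylsilane; 3 2,3-dibromoprop-1-ene
Product: 5 [(10-bromoundec-10-en-1-yl)oxy](tert-butyl)dimethylsilane, via Grignard reagent 4 (not isolated)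
Conditions: Mg, THF, 40 °C; then 3 (1.3 equiv), CuI (5 mol%), THF, −10 °C to rt
Reagents that add atoms: none
Why: Copper-catalysed allylic substitution of the allylic bromide of 3 by the alkyl Grignard reagent (SN2 and SN2' attack give the same 2-bromo-1-alkene), the vinylic C–Br bond staying inert.

**Step 3**
Reactants: 5 [(10-bromoundec-10-en-1-yl)oxy](tert-butyl)dimethylsilane; 6 (R)-2-methylglycidol
Product: 8 (2S)-13-[(tert-butyldimethylsilyl)oxy]-2-methyl-4-methylidenetridecane-1,2-diol, via alkenylmagnesium bromide 7 (not isolated)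
Conditions: 5, Mg, THF, 45 °C; 6 pre-treated with MeMgBr (1.0 equiv), THF, −40 °C; CuI (10 mol%), −40 to 0 °C
Reagents that add atoms: none
Why: Copper-catalysed Grignard opening of the 2,2-disubstituted epoxide at its CH2 terminus (the hydroxyl is first turned into its magnesium alkoxide so that no alkenyl reagent is spent on it), with no bond to the quaternary stereocentre made or broken; Payne migration of this epoxy alkoxide is degenerate and returns the same enantiomer.

**Step 4**
Reactants: 8 (2S)-13-[(tert-butyldimethylsilyl)oxy]-2-methyl-4-methylidenetridecane-1,2-diol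
Product: 10 (2S)-2-{11-[(tert-butyldimethylsilyl)oxy]-2-methylideneundecyl}-2-methyloxirane, via hydroxy tosylate 9 (not isolated)
Conditions: TsCl, Et3N, DMAP (cat.), CH2Cl2, 0 °C; then K2CO3, MeOH, rt
Reagents that add atoms: none
Why: Selective sulfonylation of the primary hydroxyl (the tertiary one is inert) followed by Williamson 3-exo-tet closure, the tertiary C–O bond being retained so that the configuration is carried over.

**Step 5**
Reactants: 10 (2S)-2-{11-[(tert-butyldimethylsilyl)oxy]-2-methylideneundecyl}-2-methyloxirane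
Product: 11 (2S)-2-{11-[(tert-butyldimethylsilyl)oxy]-2-methylideneundecyl}-2-methyloxetane
Conditions: Me3S(O)I (3 equiv), KOtBu (3 equiv), t-BuOH, 60 °C
Reagents that add atoms: trimethylsulfoxonium iodide, C[S+](C)(C)=O.[I-]
Why: Ring expansion of an epoxide to an oxetane with the Corey–Chaykovsky sulfoxonium ylide, which opens the oxirane at CH2 and lets the tertiary alkoxide displace DMSO in a 4-exo-tet closure with retention at the quaternary carbon.

**Step 6**
Reactants: 11 (2S)-2-{11-[(tert-butyldimethylsilyl)oxy]-2-methylideneundecyl}-2-methyloxetane; 12 hydrogen peroxide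
Product: 13 (3R)-14-[(tert-butyldimethylsilyl)oxy]-3-hydroperoxy-3-methyl-5-methylidenetetradecan-1-ol
Conditions: H2O2 (anhydrous, in Et2O, 10 equiv), TMSOTf (0.3 equiv), Et2O, −78 to −20 °C; NaHCO3 quench
Reagents that add atoms: none
Why: Lewis-acid-promoted perhydrolysis of a 2,2-disubstituted oxetane, in which H2O2 attacks the activated ring at the tertiary carbon opposite to the leaving oxygen (borderline SN2), so that C3–OOH forms with inversion and the (S)-oxetane should give the (R)-hydroperoxide, while low temperature and sub-stoichiometric TMSOTf spare the TBS ether and the alkene.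

**Step 7**
Reactants: 13 (3R)-14-[(tert-butyldimethylsilyl)oxy]-3-hydroperoxy-3-methyl-5-methylidenetetradecan-1-ol
Product: 15 tert-butyl{[(3R)-14-[(tert-butyldimethylsilyl)oxy]-3-hydroperoxy-3-methyl-5-methylidenetetradecyl]oxy}diphenylsilane, via bis-silylated peroxide 14 (not isolated)
Conditions: TBDPSCl (2.3 equiv), imidazole, DMAP (cat.), CH2Cl2, 0 °C to rt; then K2CO3 (cat.), MeOH, 0 °C
Reagents that add atoms: tert-butyldiphenylsilyl chloride, CC(C)(C)[Si](Cl)(c1ccccc1)c1ccccc1
Why: Imidazole-mediated silylation secures the primary alcohol as its TBDPS ether, and because the hydroperoxide is silylated too, mild methanolysis then cleaves only the peroxysilane Si–OO bond (peroxide anion being a much better leaving group than alkoxide) and returns the free OOH.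

**Step 8**
Reactants: 15 tert-butyl{[(3R)-14-[(tert-butyldimethylsilyl)oxy]-3-hydroperoxy-3-methyl-5-methylidenetetradecyl]oxy}diphenylsilane; 16 Hg(OAc)2
Product: 17 (3S,5S)-5-(acetoxymercuriomethyl)-3-{2-[(tert-butyldiphenylsilyl)oxy]ethyl}-5-{9-[(tert-butyldimethylsilyl)oxy]nonyl}-3-methyl-1,2-dioxolane
Conditions: Hg(OAc)2 (1.2 equiv), CH2Cl2, 0 °C to rt, dark
Reagents that add atoms: none
Why: Hg(OAc)2 adds reversibly to the 1,1-disubstituted C5=CH2 bond to give a mercurinium ion whose positive charge sits on the tertiary C5, and the terminal oxygen of the C3 hydroperoxide, an alpha-effect nucleophile, opens it anti at C5 with loss of AcOH. The closest known reaction type is the cycloperoxymercuration of unsaturated hydroperoxides, an intramolecular peroxymercuration that is established for homoallylic hydroperoxides. The one ring closure is 5-exo-trig and forms O1–C5, leaving CH2HgOAc exocyclic where the C5 methyl will stand. The new stereocentre C5 is controlled only by 1,3-induction from C3 in an envelope transition state that keeps the nonyl chain away from the larger silyloxyethyl arm; as both C5 substituents are CH2X groups the bias should be modest, so the C5 epimer is expected as a co-product. The step needs Markovnikov regiochemistry, secured by the tertiary cation character of C5 (attack at CH2 would be 6-endo and anti-Markovnikov). It also needs chemoselectivity, secured because this is the only alkene present and both hydroxyls are silylated, so no oxymercuration to a tetrahydropyran can compete.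

**Step 9**
Reactants: 17 (3S,5S)-5-(acetoxymercuriomethyl)-3-{2-[(tert-butyldiphenylsilyl)oxy]ethyl}-5-{9-[(tert-butyldimethylsilyl)oxy]nonyl}-3-methyl-1,2-dioxolane
Product: 18 (3S,5S)-3-{2-[(tert-butyldiphenylsilyl)oxy]ethyl}-5-{9-[(tert-butyldimethylsilyl)oxy]nonyl}-3,5-dimethyl-1,2-dioxolane
Conditions: NaBH4 (excess), 2 M aq NaOH, CH2Cl2, 0 °C; chromatography to remove the C5 epimer
Reagents that add atoms: none
Why: Hydridodemercuration, in which NaBH4 turns C–Hg into an alkylmercury hydride that collapses through the CH2 radical to the C5 methyl, the competing closure of this beta-peroxyalkyl radical to an epoxide being limited by fast hydrogen transfer at 0 °C with excess hydride, and neither stereocentre being involved.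

**Step 10**
Reactants: 18 (3S,5S)-3-{2-[(tert-butyldiphenylsilyl)oxy]ethyl}-5-{9-[(tert-butyldimethylsilyl)oxy]nonyl}-3,5-dimethyl-1,2-dioxolane
Product: 19 (3S,5S)-3-{2-[(tert-butyldiphenylsilyl)oxy]ethyl}-5-(9-hydroxynonyl)-3,5-dimethyl-1,2-dioxolane
Conditions: CSA (0.1 equiv), MeOH/CH2Cl2 (1:1), 0 °C
Reagents that add atoms: none
Why: Acid-catalysed methanolysis removes the primary TBS ether much faster than the TBDPS ether, and the dialkyl peroxide is inert to mild acid.

**Step 11**
Reactants: 19 (3S,5S)-3-{2-[(tert-butyldiphenylsilyl)oxy]ethyl}-5-(9-hydroxynonyl)-3,5-dimethyl-1,2-dioxolane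
Product: 21 (3S,5S)-3-{2-[(tert-butyldiphenylsilyl)oxy]ethyl}-3,5-dimethyl-5-{9-[(1-phenyl-1H-tetrazol-5-yl)sulfanyl]nonyl}-1,2-dioxolane, via mesylate 20 (not isolated)
Conditions: MsCl, Et3N, CH2Cl2, 0 °C; then 1-phenyl-1H-tetrazole-5-thiol, K2CO3, DMF, rt to 40 °C
Reagents that add atoms: 1-phenyl-1H-tetrazole-5-thiol, Sc1nnnn1-c1ccccc1
Why: Mesylation then SN2 displacement by the tetrazolyl thiolate installs the sulfide without the phosphine of a Mitsunobu reaction, which could deoxygenate the peroxide.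

**Step 12**
Reactants: 21 (3S,5S)-3-{2-[(tert-butyldiphenylsilyl)oxy]ethyl}-3,5-dimethyl-5-{9-[(1-phenyl-1H-tetrazol-5-yl)sulfanyl]nonyl}-1,2-dioxolane; 12 hydrogen peroxide
Product: 22 (3S,5S)-3-{2-[(tert-butyldiphenylsilyl)oxy]ethyl}-3,5-dimethyl-5-{9-[(1-phenyl-1H-tetrazol-5-yl)sulfonyl]nonyl}-1,2-dioxolane
Conditions: (NH4)6Mo7O24·4H2O (10 mol%), 30% aq H2O2, EtOH, 0 °C to rt
Reagents that add atoms: none
Why: Molybdate-catalysed peroxide oxidation of the sulfide to the sulfone, in which the dioxolane, having no oxidisable site, is inert.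

**Step 13**
Reactants: 22 (3S,5S)-3-{2-[(tert-butyldiphenylsilyl)oxy]ethyl}-3,5-dimethyl-5-{9-[(1-phenyl-1H-tetrazol-5-yl)sulfonyl]nonyl}-1,2-dioxolane; 23 (2E,4E)-hepta-2,4-dienal
Product: 24 (3S,5S)-3-{2-[(tert-butyldiphenylsilyl)oxy]ethyl}-5-[(9E,11E,13E)-hexadeca-9,11,13-trien-1-yl]-3,5-dimethyl-1,2-dioxolane
Conditions: KHMDS (1.1 equiv), DME, −60 °C, 20 min; then 23 (1.5 equiv), −60 °C to rt
Reagents that add atoms: none
Why: Julia–Kocienski olefination, in which the potassium sulfone anion adds to the dienal and Smiles rearrangement with loss of SO2 and the tetrazolone forms the C9=C10 alkene, expected mainly E for an alkyl tetrazolyl sulfone with an unsaturated aldehyde in DME; the peroxide carbons carry no hydrogen, so base cannot start a Kornblum–DeLaMare cleavage.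

**Step 14**
Reactants: 24 (3S,5S)-3-{2-[(tert-butyldiphenylsilyl)oxy]ethyl}-5-[(9E,11E,13E)-hexadeca-9,11,13-trien-1-yl]-3,5-dimethyl-1,2-dioxolane
Product: 25 2-[(3S,5S)-5-[(9E,11E,13E)-hexadeca-9,11,13-trien-1-yl]-3,5-dimethyl-1,2-dioxolan-3-yl]ethan-1-ol
Conditions: TBAF, AcOH (1:1), THF, 0 °C to rt
Reagents that add atoms: none
Why: Fluoride-mediated cleavage of the TBDPS ether, buffered with AcOH so that the triene and the peroxide see neither strong base nor acid.

**Step 15**
Reactants: 25 2-[(3S,5S)-5-[(9E,11E,13E)-hexadeca-9,11,13-trien-1-yl]-3,5-dimethyl-1,2-dioxolan-3-yl]ethan-1-ol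
Product: 27 2-[(3R,5S)-5-[(9E,11E,13E)-hexadeca-9,11,13-trien-1-yl]-3,5-dimethyl-1,2-dioxolan-3-yl]acetic acid, via beta-peroxy aldehyde 26 (not isolated)
Conditions: Dess–Martin periodinane, NaHCO3, CH2Cl2, 0 °C; then NaClO2, NaH2PO4, 2-methyl-2-butene (excess), t-BuOH/H2O, 0 °C
Reagents that add atoms: sodium chlorite, [Na+].[O-]Cl=O
Why: Dess–Martin oxidation to the aldehyde followed at once by Pinnick oxidation (2-methyl-2-butene scavenges HOCl and protects the triene) gives the acid without isolating the elimination-prone beta-peroxy aldehyde, the O–O bond being inert to both oxidants; the C3 descriptor changes from S to R only through CIP priority.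

**Compound list**
1 | 8-bromooctan-1-ol | OCCCCCCCCBr | starting material
2 | (8-bromooctyloxy)(tert-butyl)dimethylsilane | CC(C)(C)[Si](C)(C)OCCCCCCCCBr | intermediate
3 | 2,3-dibromoprop-1-ene | C=C(Br)CBr | starting material
4 | {8-[(tert-butyldimethylsilyl)oxy]octyl}magnesium bromide | CC(C)(C)[Si](C)(C)OCCCCCCCC[Mg]Br | intermediate
5 | [(10-bromoundec-10-en-1-yl)oxy](tert-butyl)dimethylsilane | C=C(Br)CCCCCCCCCO[Si](C)(C)C(C)(C)C | intermediate
6 | (R)-2-methylglycidol, [(2R)-2-methyloxiran-2-yl]methanol | OC[C@]1(C)CO1 | starting material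
7 | {11-[(tert-butyldimethylsilyl)oxy]undec-1-en-2-yl}magnesium bromide | C=C([Mg]Br)CCCCCCCCCO[Si](C)(C)C(C)(C)C | intermediate
8 | (2S)-13-[(tert-butyldimethylsilyl)oxy]-2-methyl-4-methylidenetridecane-1,2-diol | C=C(CCCCCCCCCO[Si](C)(C)C(C)(C)C)C[C@](C)(O)CO | intermediate
9 | (2S)-13-[(tert-butyldimethylsilyl)oxy]-2-hydroxy-2-methyl-4-methylidenetridecyl 4-methylbenzenesulfonate | C=C(CCCCCCCCCO[Si](C)(C)C(C)(C)C)C[C@](C)(O)COS(=O)(=O)c1ccc(C)cc1 | intermediate
10 | (2S)-2-{11-[(tert-butyldimethylsilyl)oxy]-2-methylideneundecyl}-2-methyloxirane | C=C(CCCCCCCCCO[Si](C)(C)C(C)(C)C)C[C@@]1(C)CO1 | intermediate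
11 | (2S)-2-{11-[(tert-butyldimethylsilyl)oxy]-2-methylideneundecyl}-2-methyloxetane | C=C(CCCCCCCCCO[Si](C)(C)C(C)(C)C)C[C@@]1(C)CCO1 | intermediate
12 | hydrogen peroxide | OO | starting material
13 | (3R)-14-[(tert-butyldimethylsilyl)oxy]-3-hydroperoxy-3-methyl-5-methylidenetetradecan-1-ol | C=C(CCCCCCCCCO[Si](C)(C)C(C)(C)C)C[C@](C)(CCO)OO | intermediate
14 | (3R)-O,OO-bis(tert-butyldiphenylsilyl) derivative of 13 (TBDPS ether and TBDPS peroxide) | C=C(CCCCCCCCCO[Si](C)(C)C(C)(C)C)C[C@](C)(CCO[Si](c1ccccc1)(c1ccccc1)C(C)(C)C)OO[Si](c1ccccc1)(c1ccccc1)C(C)(C)C | intermediate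
15 | tert-butyl{[(3R)-14-[(tert-butyldimethylsilyl)oxy]-3-hydroperoxy-3-methyl-5-methylidenetetradecyl]oxy}diphenylsilane | C=C(CCCCCCCCCO[Si](C)(C)C(C)(C)C)C[C@](C)(CCO[Si](c1ccccc1)(c1ccccc1)C(C)(C)C)OO | intermediate
16 | Hg(OAc)2, mercury diacetate | CC(=O)O[Hg]OC(C)=O | starting material
17 | (3S,5S)-5-(acetoxymercuriomethyl)-3-{2-[(tert-butyldiphenylsilyl)oxy]ethyl}-5-{9-[(tert-butyldimethylsilyl)oxy]nonyl}-3-methyl-1,2-dioxolane | CC(C)(C)[Si](C)(C)OCCCCCCCCC[C@@]1(C[Hg]OC(C)=O)C[C@](C)(CCO[Si](c2ccccc2)(c2ccccc2)C(C)(C)C)OO1 | intermediate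
18 | (3S,5S)-3-{2-[(tert-butyldiphenylsilyl)oxy]ethyl}-5-{9-[(tert-butyldimethylsilyl)oxy]nonyl}-3,5-dimethyl-1,2-dioxolane | CC(C)(C)[Si](C)(C)OCCCCCCCCC[C@@]1(C)C[C@](C)(CCO[Si](c2ccccc2)(c2ccccc2)C(C)(C)C)OO1 | intermediate
19 | (3S,5S)-3-{2-[(tert-butyldiphenylsilyl)oxy]ethyl}-5-(9-hydroxynonyl)-3,5-dimethyl-1,2-dioxolane | OCCCCCCCCC[C@@]1(C)C[C@](C)(CCO[Si](c2ccccc2)(c2ccccc2)C(C)(C)C)OO1 | intermediate
20 | 9-[(3S,5S)-5-{2-[(tert-butyldiphenylsilyl)oxy]ethyl}-3,5-dimethyl-1,2-dioxolan-3-yl]nonyl methanesulfonate (same compound numbering as 19, OH replaced by OMs) | CS(=O)(=O)OCCCCCCCCC[C@@]1(C)C[C@](C)(CCO[Si](c2ccccc2)(c2ccccc2)C(C)(C)C)OO1 | intermediate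
21 | (3S,5S)-3-{2-[(tert-butyldiphenylsilyl)oxy]ethyl}-3,5-dimethyl-5-{9-[(1-phenyl-1H-tetrazol-5-yl)sulfanyl]nonyl}-1,2-dioxolane | c1ccc(cc1)-n1nnnc1SCCCCCCCCC[C@@]1(C)C[C@](C)(CCO[Si](c2ccccc2)(c2ccccc2)C(C)(C)C)OO1 | intermediate
22 | (3S,5S)-3-{2-[(tert-butyldiphenylsilyl)oxy]ethyl}-3,5-dimethyl-5-{9-[(1-phenyl-1H-tetrazol-5-yl)sulfonyl]nonyl}-1,2-dioxolane | c1ccc(cc1)-n1nnnc1S(=O)(=O)CCCCCCCCC[C@@]1(C)C[C@](C)(CCO[Si](c2ccccc2)(c2ccccc2)C(C)(C)C)OO1 | intermediate
23 | (2E,4E)-hepta-2,4-dienal | CC/C=C/C=C/C=O | starting material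
24 | (3S,5S)-3-{2-[(tert-butyldiphenylsilyl)oxy]ethyl}-5-[(9E,11E,13E)-hexadeca-9,11,13-trien-1-yl]-3,5-dimethyl-1,2-dioxolane | CC/C=C/C=C/C=C/CCCCCCCC[C@@]1(C)C[C@](C)(CCO[Si](c2ccccc2)(c2ccccc2)C(C)(C)C)OO1 | intermediate
25 | 2-[(3S,5S)-5-[(9E,11E,13E)-hexadeca-9,11,13-trien-1-yl]-3,5-dimethyl-1,2-dioxolan-3-yl]ethan-1-ol | CC/C=C/C=C/C=C/CCCCCCCC[C@@]1(C)C[C@](C)(CCO)OO1 | intermediate
26 | 2-[(3R,5S)-5-[(9E,11E,13E)-hexadeca-9,11,13-trien-1-yl]-3,5-dimethyl-1,2-dioxolan-3-yl]acetaldehyde | CC/C=C/C=C/C=C/CCCCCCCC[C@@]1(C)C[C@](C)(CC=O)OO1 | intermediate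
27 | 2-[(3R,5S)-5-[(9E,11E,13E)-hexadeca-9,11,13-trien-1-yl]-3,5-dimethyl-1,2-dioxolan-3-yl]acetic acid | CC/C=C/C=C/C=C/CCCCCCCC[C@@]1(C)C[C@](C)(CC(=O)O)OO1 | target

**Totals**
Total step count: 15. Longest linear sequence: 15 steps (steps 1–15 from 8-bromooctan-1-ol).

**Steps most likely to fail**

Step 8. The closure may show little facial bias at C5, and reversal of the mercurinium ion or its capture by acetate may lower the throughput. Fallback: setting out from 15, the reversible mercuration is replaced by an irreversible halonium closure. N-Iodosuccinimide in CH2Cl2 at −40 °C should give, by the same 5-exo O1–C5 closure, (3S,5S)-3-{2-[(tert-butyldiphenylsilyl)oxy]ethyl}-5-{9-[(tert-butyldimethylsilyl)oxy]nonyl}-5-(iodomethyl)-3-methyl-1,2-dioxolane F1, from which the C5 epimer is removed by chromatography. Reduction of the C–I bond with Bu3SnH and Et3B/air in toluene at −20 °C then comes back to the route at 18.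

Step 9. The beta-peroxyalkyl radical may close onto O1 with O–O cleavage, giving an epoxide, before it is reduced. Fallback: setting out from 17, acetate is exchanged for bromide with aqueous KBr to give the bromomercurial F2. Its C–Hg bond is cleaved with Br2 and pyridine in CH2Cl2 at 0 °C to the 5-(bromomethyl)-1,2-dioxolane F3, bromine trapping any radical far faster than it can rearrange. F3 is then reduced with Bu3SnH, catalytic PhSeSePh (PhSeH formed in the flask is a much faster hydrogen donor than the stannane or a mercury hydride) and Et3B/air at 0 °C, which comes back to the route at 18.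

Step 6. The activated oxetane may ionise to a tertiary carbocation instead of undergoing direct displacement, so that the configuration at C3 is partly lost. Fallback: the perhydrolysis is kept and the configurational purity is restored by resolution of the hydroperoxide. Setting out from 15, PPTS-catalysed addition of the OOH group to (1R,2S)-2-phenylcyclohexyl prop-1-en-2-yl ether in CH2Cl2 gives diastereomeric peroxyketals. The (1R,2S)-2-phenylcyclohexyl peroxyketal of the (3R)-hydroperoxide F4 is separated by chromatography and cleaved with AcOH/THF/H2O, which comes back to the route at 15 as a single enantiomer.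

**Further compounds**
F1 | step 8 | (3S,5S)-3-{2-[(tert-butyldiphenylsilyl)oxy]ethyl}-5-{9-[(tert-butyldimethylsilyl)oxy]nonyl}-5-(iodomethyl)-3-methyl-1,2-dioxolane | CC(C)(C)[Si](C)(C)OCCCCCCCCC[C@@]1(CI)C[C@](C)(CCO[Si](c2ccccc2)(c2ccccc2)C(C)(C)C)OO1
F2 | step 9 | (3S,5S)-5-(bromomercuriomethyl)-3-{2-[(tert-butyldiphenylsilyl)oxy]ethyl}-5-{9-[(tert-butyldimethylsilyl)oxy]nonyl}-3-methyl-1,2-dioxolane | CC(C)(C)[Si](C)(C)OCCCCCCCCC[C@@]1(C[Hg]Br)C[C@](C)(CCO[Si](c2ccccc2)(c2ccccc2)C(C)(C)C)OO1
F3 | step 9 | (3S,5S)-5-(bromomethyl)-3-{2-[(tert-butyldiphenylsilyl)oxy]ethyl}-5-{9-[(tert-butyldimethylsilyl)oxy]nonyl}-3-methyl-1,2-dioxolane | CC(C)(C)[Si](C)(C)OCCCCCCCCC[C@@]1(CBr)C[C@](C)(CCO[Si](c2ccccc2)(c2ccccc2)C(C)(C)C)OO1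
F4 | step 6 | 2-{[(1R,2S)-2-phenylcyclohexyl]oxy}propan-2-yl peroxide of (3R)-15 | C=C(CCCCCCCCCO[Si](C)(C)C(C)(C)C)C[C@](C)(CCO[Si](c1ccccc1)(c1ccccc1)C(C)(C)C)OOC(C)(C)O[C@@H]1CCCC[C@H]1c1ccccc1
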